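Working the flask up early or leaving it to 2.0 h is a real choice if the ratio of other capture product to target moves with time, so that ratio is wanted at the times below.

- larch: starting material 1.1 M; first nucleophile 1.1 equiv; second nucleophile 1.2 equiv; the very flask that is asked about, followed so far
- flask: starting material 1.1 M; first nucleophile 1.10 equiv; second nucleophile 1.20 equiv; time 2.0 h

- larch (time / min: other capture product / %, target / %, starting material / %): 4.00: 36.9, 17.7, 22.3; 6.00: 42.8, 19.7, 9.9; 8.00: 44.5, 21.3, 5.4; 15.0: 46.4, 21.9, 0; 20.0: 46.8, 22.3, 0.2; 30.0: 46.8, 22.6, 0; 50.0: 46.7, 21.7, 0.1

(standard deviation of a reading: 0.5 percentage points)

- target is meant together with its crystals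
- solid, in amounts per volume of the solution: crystals
- what was read earlier has a scatter of 0.5 percentage points, one standard deviation
- steps under discussion: first nucleophile + intermediate -> target; crystals <-> target; intermediate -> side product; intermediate -> solvolysis product; second nucleophile + intermediate -> other capture product; starting material -> intermediate

1. ratio of other capture product to target at 4.0 s
2. ratio of other capture product to target at 3.0 min
3. ratio of other capture product to target at 2.0 h
4. which of other capture product and target there is more of at 2.0 h

The larch run is this same flask, followed so far. Take the main step first: starting material decays to intermediate, and the reading of 22.3% at 4.00 min gives a first-order half-life of 1.85 min. Counted in half-lives, 4.0 s is 0.0360, 3.0 min is 1.62 and 2.0 h is 64.9. So 2.47% has turned over at the early time and 67.5% at the middle one, while the larch readings of starting material stay within scatter of zero from 15.0 min.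

Now add the capture. Each nucleophile takes intermediate at a rate proportional to its own concentration, so the two products form in the instantaneous ratio S[second nucleophile]/[first nucleophile]. Dividing the two rate laws removes the intermediate, and S, the selectivity factor, becomes the logarithm of the fraction of second nucleophile left over that of the fraction of first nucleophile left. The larch plateau reads 46.8% other capture product and 22.2% target, which leaves 61.0% and 79.8% of the two charges, so S = 2.19.

Then add the depletion. At zero conversion the ratio is S times the charges, 2.39, and it declines from there as second nucleophile falls further than first. Taking target in step with conversion, first nucleophile stands at 86.4% of its charge at 3.0 min, which gives a cumulative ratio of 2.20, and the larch plateau reads 2.11. Neither product accounts for 31.0% of the charge on the larch plateau.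

The forecast gives 2.37 (2.12 to 2.55), 2.19 (2.07 to 2.3) and 2.11 (2.05 to 2.17), with other capture product ahead, on the ground that “crystals count as target, so crystallisation cannot shift the ratio”.

The flask gives 2.36, 2.18 and 2.09, with other capture product ahead at 47.0% against 22.5% target.

    first nucleophile + intermediate → target (k = 0.830 M⁻¹ s⁻¹)
    crystals ⇌ target, rate k2*(cs2 - [target]) while solid is left; crystals form when [target] > cs2 (solubility = 0.100 M, k = 1.90 s⁻¹)
    intermediate → side product (k = 0.0140 s⁻¹)
    intermediate → solvolysis product (k = 1.20 s⁻¹)
    second nucleophile + intermediate → other capture product (k = 1.80 M⁻¹ s⁻¹)
    starting material → intermediate (k = 0.00630 s⁻¹)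

In this flask the lifetime of intermediate against solvolysis, 0.833 s, is far shorter than the 1.8 min half-life of starting material. At 0.0306 h intermediate is made and used at a ratio of 0.999. Of the 22.5% target, 13.4% stands as crystals, and the saturation of target changes the final ratio by nothing. In the neighbour flask charged with 0.280 equiv of first nucleophile, S gives a starting ratio of 9.39. The computed neighbour has 9.26 at 4.0 s and 7.97 at 2.0 h, with 6.93% target.

The readings come from a simulation from invented constants, noise included.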